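The closed, stirred vessel holds a racemate with a single-handed free catalyst, and the books here are kept on left-handed substrate, the limiting reagent for left-handed product, because partner stands at 1.68 M against 0.840 M of both substrates together.

| flask | left-handed substrate | right-handed substrate | partner | free catalyst | precatalyst | remark | time |
|---|---|---|---|---|---|---|---|
| south-east | 0.42 M | 0.42 M | 1.68 M | 21 mM | 4.2 mM | the very flask that is asked about, followed so far |  |
| north-west | 0.42 M | 0.42 M | 2.5 M | 21 mM | 4.2 mM | run made earlier |  |
| flask | 0.42 M | 0.42 M | 1.68 M | 21 mM | 4.2 mM |  | 1.5 h |

- south-east (time / min: left-handed product / %): 5.00: 15.6; 15.0: 34.2; 25.0: 42.3; 40.0: 45.8; 50.0: 48.2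
- north-west (time / min: left-handed product / %): 1.50: 9.7; 3.00: 17.1; 5.00: 24.0; 6.00: 26.6; 8.00: 31.5

(scatter of a reading: 1 percentage point)

- beta: change nothing and wait 25 min more
- eta: at 1.5 h take out 90 % of the left-handed product then present, then wait 25 min
- alpha: at 1.5 h add free catalyst, 100 % of the amount charged, then wait 25 min

- free catalyst is single-handed; left-handed substrate and right-handed substrate are mirror images of each other, charged as a racemate, each of them at the stated concentration
- left-handed product that was removed still counts
- "the catalyst" is free catalyst with its forms; racemization catalyst is a second catalyst
- additions bring no volume worth counting

- left-handed product, in percent of the left-handed substrate and right-handed substrate together first charged, at 1.5 h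
- which option adds most left-handed product ("none" when 2 percentage points or less is all one gets) (beta / eta / alpha / none)
- left-handed product present, with what was taken out counted in, in percent of the left-handed substrate and right-handed substrate together first charged, after eta
- left-handed product present, with what was taken out counted in, in percent of the left-handed substrate and right-handed substrate together first charged, after alpha

The ledger opens with [left-handed substrate] at 50.0 % of the charge. Each point booked as left-handed product is debited from that entry, and what remains is called the room. In the south-east run, the room is 7.7 percentage points at 25.0 min and 1.8 points at 50.0 min. Dividing the second by the first gives 0.234, the survival share: the part of the room that outlasts a wait of 25 min. This is a rough reading, since the scatter is 1 point on a room of 1.8 points.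

Carried to 1.5 h, the room of the asked flask becomes 0.18 points, so my own reckoning for now is 49.8 %. Beta then books 0.13 points. Eta moves no substrate entry in this ledger, so this reckoning books for it what it books for beta. This ledger has no inflow to the left-handed substrate entry, so it books alpha at the whole room, an estimate smaller than the 2 points required, and my answer is none.

The forecast gives 49.5 %, which is lower than my figure, and none, with 49.8 % after eta and 49.8 % after alpha. It holds that the product is “capped near 50% of the total”.

The asked flask gives 51.7 %, best none, 52.3 % after eta and 52.5 % after alpha, so the forecast held.

    left-handed substrate + racemization catalyst ⇌ right-handed substrate + racemization catalyst, rate k1*[racemization catalyst]*[left-handed substrate] forward; the back reaction follows from the equilibrium constant (k = 1.30 L mol⁻¹ min⁻¹)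
    partner + precatalyst → racemization catalyst + spent reagent (k = 0.0300 L mol⁻¹ min⁻¹)
    partner + free catalyst + right-handed substrate → free catalyst + right-handed product (k = 1.20 L² mol⁻² min⁻¹)
    partner + free catalyst + left-handed substrate → free catalyst + left-handed product (k = 2.70 L² mol⁻² min⁻¹)
    2 racemization catalyst ⇌ resting dimer, settled at all times (K = 34.0 L mol⁻¹)

The asked flask overruns the ledger's opening entry by 1.7 points, yet left-handed substrate forms product 47 times as fast as it inverts at 8.62 min and 12 times as fast at 90.0 min (forward step alone). The largest gain, 0.73 points with alpha, is more than the reckoned room of 0.18 points, so that room was no limit, and the answer none stands because the gain is less than 2 points. The survival share applied to the 0.640 % of left-handed substrate standing there gives 0.49 points for beta, against a computed 0.57 points. For the same flask read at 40 min, the share gives 46.8 %, and the computed value is 47.3 %.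

Readings and results stem from a simulated flask from invented constants; scatter was added.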